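The ratio of side product to target is what you are after, so look at it directly, with both products as fractions of the substrate charged.

| flask | substrate | capture agent | remark | time |
|---|---|---|---|---|
| green | 0.20 M | 0.20 M | the very flask that is asked about, followed so far |  |
| teal | 0.40 M | 0.20 M | run made earlier |  |
| flask | 0.20 M | 0.200 M |  | 6.0 d |

- green (time / h: side product / %, target / %, substrate / %): 1.33: 0, 2, 83; 3.00: 0, 2, 67; 8.00: 1, 8, 43; 15.0: 2, 4, 31
- teal (time / d: side product / %, target / %, substrate / %): 0.500: 5, 3, 31; 1.04: 6, 13, 22; 2.50: 8, 12, 16; 6.00: 12, 23, 7

(standard deviation of a reading: 2 percentage points)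

- ratio of side product to target at 5.0 h
- ratio of side product to target at 6.0 d

Single readings won't carry it: the scatter is 2 percentage points, and the green side product reads 0 %, 0 %, 1 % and 2 %. So pool them. Summed over both runs, side product comes to 34.0 % and target to 67.0 %. Their quotient, 0.507, is the pooled split, the side product formed per unit of target, a selectivity factor read from the readings.

Now put it back into the green run, the one that looks different. Its target sums to 16.0 %, so the split expects 8.11 % of side product, and the readings sum to 3.00 %. That gap is 1.3 points per reading, smaller than the scatter of one reading, though the green run is itself part of the pool. In the teal run, the first two readings give a quotient of 0.688 and the last two 0.571. So you keep one number for these readings and commit to 0.507 at both times.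

The forecast differs, giving 0.2 at 5.0 h and 0.27 at 6.0 d, on the view that “the ratio scales with concentration”.

The flask gives 0.448 at 5.0 h and 0.448 at 6.0 d.

    substrate ⇌ intermediate A (K = 0.710, k = 0.100 h⁻¹)
    substrate → intermediate B (k = 0.0130 h⁻¹)
    intermediate A ⇌ intermediate C (K = 0.340, k = 0.990 h⁻¹)
    intermediate B → target (k = 0.290 h⁻¹)
    intermediate B → side product (k = 0.130 h⁻¹)
    substrate ⇌ intermediate C (k = 0.0680 h⁻¹)
    capture agent + intermediate A → trapped intermediate (k = 0.870 L mol⁻¹ h⁻¹)

Target and side product both leave intermediate B, with rate constants 0.29 h⁻¹ and 0.13 h⁻¹, whose quotient is 0.448. On this flask, your split times its 14.8 % of target at 6.00 d expects 7.50 % of side product, and it holds 6.65 %. The neighbouring flask, charged with 0.80 M of substrate, holds 32.3 % of target at 6.00 d, so the split expects 16.4 % of side product. It holds 14.5 %, a ratio of 0.448.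

(The data stem from a simulated flask with constants of no real substance.)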